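**Strategy.** The target is cut along the 1,5-dicarbonyl path enone C=O–Cb–Ca–C3'H2–C2'=O, which runs through the two cis methyl-bearing quaternary carbons of the cyclopentane ring. A de Mayo sequence builds it: [2+2] photocycloaddition of a menthone-derived spiro 1,3-dioxin-4-one (a formylacetate equivalent) onto symmetrical 1,2-dimethylcyclopentene forms Cb–C(formyl), Ca–C3' and a cis-fused cyclobutane with four stereocentres in one operation; retro-aldol then releases a formyl ester. The ester arm becomes a dithiane that opens an (S)-alkynyl epoxide (sets C2), the pyran ring is closed at O1–C8a by Pd-catalysed etherification, and the aldehyde arm ends as the Z-enone by alkynylation and Lindlar reduction.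

Key step: step 3

Atom labels: chromene O1, C2, C3, C4, C4a–C8a; C1' = CH2 on C2, C2' = side-chain ketone, C3' = CH2 on Ca; Ca and Cb = cyclopentane carbons bearing C3' and the enone carbonyl.
Assumption: the alkene adds to the dioxinone face turned away from the isopropyl-bearing menthane carbon (C7); the menthone enantiomer is chosen to deliver (1S,2S)-8.

Step 1
Reactants: 1 5-(methoxymethylidene)-2,2-dimethyl-1,3-dioxane-4,6-dione
Product: 2 5-(hydroxymethylidene)-2,2-dimethyl-1,3-dioxane-4,6-dione (formyl Meldrum's acid)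
Conditions: 2 M aq. HCl, rt; filter
Reagents that add atoms: water, O
Why: Enol-ether hydrolysis by addition–elimination at the vinylogous ester carbon exchanges OMe for OH, and the acidic enol should precipitate before the acetonide is attacked.

Step 2
Reactants: 2 formyl Meldrum's acid; 3 menthone of the appropriate handedness
Product: 5 10-methyl-7-(propan-2-yl)-1,5-dioxaspiro[5.5]undec-2-en-4-one, via formylketene 4 (not isolated)
Conditions: 3 (3 equiv), toluene, 110 °C; spiro epimers separated by chromatography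
Reagents that add atoms: none
Why: Thermal retro-[4+2] loss of acetone and CO2 gives formylketene, which the ketone C=O traps in a hetero-Diels–Alder reaction; the spiro centre C6 forms without control, so epimer 5 is separated and kept, and the two menthone centres are not touched.

Step 3
Reactants: 5 spiro dioxinone; 6 1,2-dimethylcyclopentene
Product: 7 cis-anti-cis cyclobutane photoadduct of 5 and 6 (all four new centres S)
Conditions: hν (300 nm, Pyrex), 6 (10 equiv), acetone–MeCN 1:9, degassed, −40 °C; 7 purified to a single diastereomer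
Reagents that add atoms: none
Why: Acetone-sensitised excitation gives the triplet dioxinone, which adds to the electron-rich alkene through a triplet 1,4-biradical that closes to the cyclobutane after spin inversion; this is the photochemical half of a de Mayo reaction. The closest known reaction type is the [2+2] photocycloaddition of menthone-derived spiro 1,3-dioxin-4-ones with cyclopentene and with tetrasubstituted alkenes. The one new ring, the cyclobutane, is closed by radical–radical coupling of the 1,4-biradical and can only be cis-fused to the cyclopentane and to the dioxanone, which places the two methyls cis. C5 and C6 of the dioxanone are set by π-facial attack anti to C7 of the menthane, whose isopropyl group hangs over the other face; Ca and Cb are set by the exo orientation of the alkene, with its three ring CH2 groups turned away from the dioxinone and menthane. The step therefore needs facial and exo selectivity but no regioselectivity, because the alkene is symmetrical; the spiro auxiliary, low temperature and excess alkene serve the former, and allylic hydrogen transfer inside the biradical is the main expected loss.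

Step 4
Reactants: 7 photoadduct
Product: 8 methyl 2-[(1S,2S)-2-formyl-1,2-dimethylcyclopentyl]acetate
Conditions: K2CO3 (0.2 equiv), MeOH, 0 °C → rt; menthone recovered
Reagents that add atoms: methanol, CO
Why: Methanolysis of the acetal-lactone releases menthone and a cyclobutanol β-hydroxy ester, whose strain-driven retro-aldol cleavage of the former C5–C6 bond gives the 1,5-formyl ester; both stereocentres are quaternary and cannot epimerise.

Step 5
Reactants: 8 formyl ester
Product: 10 (4aS,7aS)-4a,7a-dimethylhexahydrocyclopenta[c]pyran-3(1H)-one, via hydroxy ester 9 (not isolated)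
Conditions: NaBH4, MeOH, 0 °C; aq. NH4Cl; then TsOH·H2O (cat.), CH2Cl2, rt
Reagents that add atoms: none
Why: Chemoselective borohydride reduction of the aldehyde beside the ester, then acid-catalysed lactonisation of the cis δ-hydroxy ester; no stereocentre is formed.

Step 6
Reactants: 10 lactone
Product: 11 (4aS,7aS)-4a,7a-dimethyloctahydrocyclopenta[c]pyran-3-ol (anomers)
Conditions: DIBAL-H (1.1 equiv), CH2Cl2, −78 °C; Rochelle salt
Reagents that add atoms: none
Why: DIBAL-H reduction of a lactone stops at the lactol because the tetrahedral aluminate survives at −78 °C; the anomeric mixture is of no consequence.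

Step 7
Reactants: 11 lactol
Product: 12 {(1S,2S)-2-[(1,3-dithian-2-yl)methyl]-1,2-dimethylcyclopentyl}methanol
Conditions: HS(CH2)3SH (1.2 equiv), BF3·OEt2 (0.3 equiv), CH2Cl2, −20 → 0 °C
Reagents that add atoms: propane-1,3-dithiol, SCCCS
Why: Lewis-acid-catalysed thioacetalisation of the lactol (a masked hydroxy aldehyde) gives the open-chain 1,3-dithiane at C2' and frees the neopentyl alcohol.

Step 8
Reactants: 12 hydroxy dithiane
Product: 13 tert-butyl({(1S,2S)-2-[(1,3-dithian-2-yl)methyl]-1,2-dimethylcyclopentyl}methoxy)diphenylsilane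
Conditions: TBDPSCl, imidazole, DMAP (cat.), DMF, rt → 40 °C
Reagents that add atoms: tert-butyl(chloro)diphenylsilane, CC(C)(C)[Si](Cl)(c1ccccc1)c1ccccc1
Why: Standard silylation of a primary alcohol; TBDPS is chosen because it should survive t-BuLi, trifluoroacetic acid in methanol and carbonate bases.

Step 9
Reactants: 14 (S)-2-methylglycidol
Product: 16 (2S)-2-(2,2-dibromoethenyl)-2-methyloxirane, via epoxy aldehyde 15 (not isolated)
Conditions: IBX, EtOAc, 75 °C; filter; filtrate into CBr4/PPh3, CH2Cl2, 0 °C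
Reagents that add atoms: carbon tetrabromide, BrC(Br)(Br)Br
Why: IBX oxidation gives the volatile epoxy aldehyde, which is filtered straight into the Ramirez ylide for Corey–Fuchs dibromo-olefination; the quaternary stereocentre has no α-hydrogen and is unchanged.

Step 10
Reactants: 16 dibromo-olefin
Product: 18 trimethyl{[(2S)-2-methyloxiran-2-yl]ethynyl}silane, via lithium acetylide 17 (not isolated)
Conditions: n-BuLi (2.1 equiv), THF, −78 °C; TMSCl, −78 °C → rt
Reagents that add atoms: chlorotrimethylsilane, C[Si](C)(C)Cl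
Why: Second stage of the Corey–Fuchs reaction (Br/Li exchange, Fritsch–Buttenberg–Wiechell rearrangement, deprotonation) gives the acetylide, which is C-silylated; the epoxide tolerates n-BuLi at −78 °C.

Step 11
Reactants: 13 silyl ether dithiane; 18 silylalkynyl epoxide
Product: 21 (2R)-1-[2-({(1S,2S)-2-[(tert-butyldiphenylsilyloxy)methyl]-1,2-dimethylcyclopentyl}methyl)-1,3-dithian-2-yl]-2-methylbut-3-yn-2-ol, via lithiated dithiane 19 (not isolated), via silylalkyne alkoxide 20 (not isolated)
Conditions: t-BuLi (1.05 equiv), THF–HMPA 9:1, −78 °C; 18 (1.3 equiv), −78 → −20 °C; then MeOH, K2CO3, rt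
Reagents that add atoms: none
Why: Corey–Seebach dithiane anion opens the 2,2-disubstituted epoxide by SN2 attack at its CH2 terminus (C1'–C2' bond), so no bond at C2 is broken and the epoxide configuration is carried over (R by CIP); methoxide then cleaves the C(sp)–Si bond.

Step 12
Reactants: 21 dithiane alkynol
Product: 22 (3R)-6-{(1S,2S)-2-[(tert-butyldiphenylsilyloxy)methyl]-1,2-dimethylcyclopentyl}-5,5-dimethoxy-3-methylhex-1-yn-3-ol
Conditions: PhI(OCOCF3)2 (1.5 equiv), anhydrous MeOH, 0 °C; NaHCO3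
Reagents that add atoms: methanol, CO
Why: Oxidative dethioketalisation with a hypervalent iodine reagent in methanol traps the oxocarbenium ion as the dimethyl ketal, which removes sulfur before the Pd steps and masks the ketone so that the tertiary aldol cannot undergo retro-aldol under base.

Step 13
Reactants: 23 4-methoxy-2-methylaniline
Product: 24 2-iodo-4-methoxy-6-methylaniline
Conditions: NIS, MeCN, 0 °C → rt
Reagents that add atoms: N-iodosuccinimide, O=C1CCC(=O)N1I
Why: Electrophilic aromatic iodination goes to the only free position ortho to the amino group, the para position being blocked by OMe.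

Step 14
Reactants: 24 iodoaniline
Product: 26 2-bromo-1-iodo-5-methoxy-3-methylbenzene, via arenediazonium bromide 25 (not isolated)
Conditions: t-BuONO, CuBr2, MeCN, 0 → 60 °C
Reagents that add atoms: copper(II) bromide, Br[Cu]Br
Why: Non-aqueous Sandmeyer bromo-dediazoniation replaces NH2 by Br through the diazonium salt while the C–I bond is kept.

Step 15
Reactants: 22 ketal alkynol; 26 bromo-iodoarene
Product: 27 (3R)-1-(2-bromo-5-methoxy-3-methylphenyl)-6-{(1S,2S)-2-[(tert-butyldiphenylsilyloxy)methyl]-1,2-dimethylcyclopentyl}-5,5-dimethoxy-3-methylhex-1-yn-3-ol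
Conditions: PdCl2(PPh3)2 (3 mol%), CuI (5 mol%), Et3N–THF, rt → 40 °C
Reagents that add atoms: none
Why: Sonogashira coupling is selective for C–I over the flanked C–Br and forms the C4–C4a bond without touching the carbinol centre.

Step 16
Reactants: 27 aryl alkyne
Product: 28 (1Z,3R)-1-(2-bromo-5-methoxy-3-methylphenyl)-6-{(1S,2S)-2-[(tert-butyldiphenylsilyloxy)methyl]-1,2-dimethylcyclopentyl}-5,5-dimethoxy-3-methylhex-1-en-3-ol
Conditions: H2 (1 atm), Lindlar catalyst, quinoline, EtOAc, rt
Reagents that add atoms: none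
Why: Lindlar syn-semihydrogenation sets the Z alkene that brings the tertiary hydroxyl within reach of the C–Br carbon; the poisoned catalyst should spare the aryl bromide.

Step 17
Reactants: 28 (Z)-bromostyrenyl carbinol
Product: 29 tert-butyl{[(1S,2S)-2-{2,2-dimethoxy-3-[(2R)-6-methoxy-2,8-dimethyl-2H-chromen-2-yl]propyl}-1,2-dimethylcyclopentyl]methoxy}diphenylsilane
Conditions: Pd(OAc)2 (5 mol%), 2-(di-tert-butylphosphino)-1,1'-binaphthyl (6 mol%), Cs2CO3, toluene, 80 °C
Reagents that add atoms: none
Why: Buchwald-type Pd-catalysed intramolecular C–O coupling of an aryl bromide with a tertiary alkoxide (no β-hydrogen) closes the 2H-pyran ring at O1–C8a; the C2–O bond is never broken, so C2 stays R.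

Step 18
Reactants: 29 chromene silyl ether
Product: 30 [(1S,2S)-2-{2,2-dimethoxy-3-[(2R)-6-methoxy-2,8-dimethyl-2H-chromen-2-yl]propyl}-1,2-dimethylcyclopentyl]methanol
Conditions: TBAF, THF, rt → 40 °C
Reagents that add atoms: none
Why: Fluoride-driven desilylation; ketal, aryl ether and chromene alkene are inert to TBAF.

Step 19
Reactants: 30 primary alcohol
Product: 31 (1S,2S)-2-{2,2-dimethoxy-3-[(2R)-6-methoxy-2,8-dimethyl-2H-chromen-2-yl]propyl}-1,2-dimethylcyclopentane-1-carbaldehyde
Conditions: DMP, NaHCO3, CH2Cl2, 0 °C → rt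
Reagents that add atoms: none
Why: Dess–Martin oxidation gives the non-enolisable neopentyl aldehyde; the buffer protects the ketal.

Step 20
Reactants: 31 aldehyde; 32 2-methylbut-3-yn-2-ol
Product: 33 1-[(1S,2S)-2-{2,2-dimethoxy-3-[(2R)-6-methoxy-2,8-dimethyl-2H-chromen-2-yl]propyl}-1,2-dimethylcyclopentyl]-4-methylpent-2-yne-1,4-diol (both C1 epimers)
Conditions: 32 (3 equiv), n-BuLi (6 equiv), THF, −78 → 0 °C; then 31, −78 °C → rt; aq. NH4Cl
Reagents that add atoms: none
Why: 1,2-Addition of the lithium acetylide (O,C-dianion of the alkynol) to the aldehyde while C2' is still a ketal; the new carbinol centre forms as a mixture and is erased by the next oxidation.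

Step 21
Reactants: 33 propargylic diol
Product: 34 1-[(1S,2S)-2-{2,2-dimethoxy-3-[(2R)-6-methoxy-2,8-dimethyl-2H-chromen-2-yl]propyl}-1,2-dimethylcyclopentyl]-4-hydroxy-4-methylpent-2-yn-1-one
Conditions: DMP, NaHCO3, CH2Cl2, rt
Reagents that add atoms: none
Why: Dess–Martin oxidation converts the secondary propargylic alcohol into the ynone; the tertiary alcohol cannot be oxidised.

Step 22
Reactants: 34 ynone ketal
Product: 35 4-hydroxy-1-[(1S,2S)-2-{3-[(2R)-6-methoxy-2,8-dimethyl-2H-chromen-2-yl]-2-oxopropyl}-1,2-dimethylcyclopentyl]-4-methylpent-2-yn-1-one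
Conditions: PPTS (cat.), acetone–H2O 10:1, rt
Reagents that add atoms: water, O
Why: Mild acid-catalysed ketal hydrolysis frees the C2' ketone; no base is used from here on, so the β-aryloxy ketone cannot eliminate.

Step 23
Reactants: 35 ynone
Product: 36 (2Z)-4-hydroxy-1-[(1S,2S)-2-{3-[(2R)-6-methoxy-2,8-dimethyl-2H-chromen-2-yl]-2-oxopropyl}-1,2-dimethylcyclopentyl]-4-methylpent-2-en-1-one (CNP0137762.2)
Conditions: H2 (1 atm), Lindlar catalyst, quinoline, EtOAc, 0 °C; stopped at one equivalent of H2
Reagents that add atoms: none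
Why: Lindlar semihydrogenation adds H2 syn to the ynone and so sets the Z enone; the cis-disubstituted chromene alkene is expected to be much slower on the poisoned catalyst.

**Compound list**

1 | 5-(methoxymethylidene)-2,2-dimethyl-1,3-dioxane-4,6-dione | COC=C1C(=O)OC(C)(C)OC1=O | starting material
2 | 5-(hydroxymethylidene)-2,2-dimethyl-1,3-dioxane-4,6-dione | OC=C1C(=O)OC(C)(C)OC1=O | intermediate
3 | menthone, trans-5-methyl-2-(propan-2-yl)cyclohexan-1-one (its hand not drawn in 3, 5 or 7) | CC1CCC(C(=O)C1)C(C)C | starting material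
4 | formylketene | O=CC=C=O | intermediate (not isolated)
5 | 10-methyl-7-(propan-2-yl)-1,5-dioxaspiro[5.5]undec-2-en-4-one (methyl trans and O5 cis to isopropyl) | CC1CCC(C2(C1)OC=CC(=O)O2)C(C)C | intermediate
6 | 1,2-dimethylcyclopentene | CC1=C(C)CCC1 | starting material
7 | cis-anti-cis photoadduct: 1,3-dioxan-4-one spiro to the menthane (spiro C as in 5), fused at C5(S)–C6(S) to a cyclobutane that is cis-fused to the 1,2-dimethylcyclopentane (Ca S, Cb S; methyls syn to the dioxanone) | CC1CCC(C2(C1)O[C@H]3[C@@H](C(=O)O2)[C@]4(C)CCC[C@]34C)C(C)C | intermediate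
8 | methyl 2-[(1S,2S)-2-formyl-1,2-dimethylcyclopentyl]acetate | COC(=O)C[C@]1(C)CCC[C@]1(C)C=O | intermediate
9 | methyl 2-[(1S,2S)-2-(hydroxymethyl)-1,2-dimethylcyclopentyl]acetate | COC(=O)C[C@]1(C)CCC[C@]1(C)CO | intermediate (not isolated)
10 | (4aS,7aS)-4a,7a-dimethylhexahydrocyclopenta[c]pyran-3(1H)-one | O=C1C[C@]2(C)CCC[C@]2(C)CO1 | intermediate
11 | (4aS,7aS)-4a,7a-dimethyloctahydrocyclopenta[c]pyran-3-ol (anomers) | OC1C[C@]2(C)CCC[C@]2(C)CO1 | intermediate
12 | {(1S,2S)-2-[(1,3-dithian-2-yl)methyl]-1,2-dimethylcyclopentyl}methanol | C1CSC(SC1)C[C@]2(C)CCC[C@]2(C)CO | intermediate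
13 | tert-butyl({(1S,2S)-2-[(1,3-dithian-2-yl)methyl]-1,2-dimethylcyclopentyl}methoxy)diphenylsilane | C1CSC(SC1)C[C@]2(C)CCC[C@]2(C)CO[Si](c3ccccc3)(c3ccccc3)C(C)(C)C | intermediate
14 | (S)-2-methylglycidol, [(2S)-2-methyloxiran-2-yl]methanol | C[C@]1(CO)CO1 | starting material
15 | (2R)-2-methyloxirane-2-carbaldehyde | C[C@]1(C=O)CO1 | intermediate (not isolated)
16 | (2S)-2-(2,2-dibromoethenyl)-2-methyloxirane | C[C@]1(C=C(Br)Br)CO1 | intermediate
17 | lithium [(2S)-2-methyloxiran-2-yl]ethynide | C[C@]1(C#C[Li])CO1 | intermediate (not isolated)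
18 | trimethyl{[(2S)-2-methyloxiran-2-yl]ethynyl}silane | C[C@]1(C#C[Si](C)(C)C)CO1 | intermediate
19 | 2-lithio derivative of 13 | [Li]C1(SCCCS1)C[C@]2(C)CCC[C@]2(C)CO[Si](c3ccccc3)(c3ccccc3)C(C)(C)C | intermediate (not isolated)
20 | lithium alkoxide of the (2R)-4-(trimethylsilyl)but-3-yn-2-ol adduct of 19 and 18 | C[Si](C)(C)C#C[C@](C)(O[Li])CC1(SCCCS1)C[C@]2(C)CCC[C@]2(C)CO[Si](c3ccccc3)(c3ccccc3)C(C)(C)C | intermediate (not isolated)
21 | (2R)-1-[2-({(1S,2S)-2-[(tert-butyldiphenylsilyloxy)methyl]-1,2-dimethylcyclopentyl}methyl)-1,3-dithian-2-yl]-2-methylbut-3-yn-2-ol | C#C[C@](C)(O)CC1(SCCCS1)C[C@]2(C)CCC[C@]2(C)CO[Si](c3ccccc3)(c3ccccc3)C(C)(C)C | intermediate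
22 | (3R)-6-{(1S,2S)-2-[(tert-butyldiphenylsilyloxy)methyl]-1,2-dimethylcyclopentyl}-5,5-dimethoxy-3-methylhex-1-yn-3-ol | C#C[C@](C)(O)CC(OC)(OC)C[C@]2(C)CCC[C@]2(C)CO[Si](c3ccccc3)(c3ccccc3)C(C)(C)C | intermediate
23 | 4-methoxy-2-methylaniline | COc1ccc(N)c(C)c1 | starting material
24 | 2-iodo-4-methoxy-6-methylaniline | COc1cc(C)c(N)c(I)c1 | intermediate
25 | 2-iodo-4-methoxy-6-methylbenzenediazonium bromide | COc1cc(C)c([N+]#N)c(I)c1.[Br-] | intermediate (not isolated)
26 | 2-bromo-1-iodo-5-methoxy-3-methylbenzene | COc1cc(C)c(Br)c(I)c1 | intermediate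
27 | (3R)-1-(2-bromo-5-methoxy-3-methylphenyl)-6-{(1S,2S)-2-[(tert-butyldiphenylsilyloxy)methyl]-1,2-dimethylcyclopentyl}-5,5-dimethoxy-3-methylhex-1-yn-3-ol | COc1cc(C)c(Br)c(c1)C#C[C@](C)(O)CC(OC)(OC)C[C@]2(C)CCC[C@]2(C)CO[Si](c3ccccc3)(c3ccccc3)C(C)(C)C | intermediate
28 | (1Z,3R)-1-(2-bromo-5-methoxy-3-methylphenyl)-6-{(1S,2S)-2-[(tert-butyldiphenylsilyloxy)methyl]-1,2-dimethylcyclopentyl}-5,5-dimethoxy-3-methylhex-1-en-3-ol | COc1cc(C)c(Br)c(c1)/C=C\[C@](C)(O)CC(OC)(OC)C[C@]2(C)CCC[C@]2(C)CO[Si](c3ccccc3)(c3ccccc3)C(C)(C)C | intermediate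
29 | tert-butyl{[(1S,2S)-2-{2,2-dimethoxy-3-[(2R)-6-methoxy-2,8-dimethyl-2H-chromen-2-yl]propyl}-1,2-dimethylcyclopentyl]methoxy}diphenylsilane | COc1cc(C)c2c(c1)C=C[C@@](C)(CC(OC)(OC)C[C@]3(C)CCC[C@]3(C)CO[Si](c4ccccc4)(c4ccccc4)C(C)(C)C)O2 | intermediate
30 | [(1S,2S)-2-{2,2-dimethoxy-3-[(2R)-6-methoxy-2,8-dimethyl-2H-chromen-2-yl]propyl}-1,2-dimethylcyclopentyl]methanol | COc1cc(C)c2c(c1)C=C[C@@](C)(CC(OC)(OC)C[C@]3(C)CCC[C@]3(C)CO)O2 | intermediate
31 | (1S,2S)-2-{2,2-dimethoxy-3-[(2R)-6-methoxy-2,8-dimethyl-2H-chromen-2-yl]propyl}-1,2-dimethylcyclopentane-1-carbaldehyde | COc1cc(C)c2c(c1)C=C[C@@](C)(CC(OC)(OC)C[C@]3(C)CCC[C@]3(C)C=O)O2 | intermediate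
32 | 2-methylbut-3-yn-2-ol | CC(C)(O)C#C | starting material
33 | 1-[(1S,2S)-2-{2,2-dimethoxy-3-[(2R)-6-methoxy-2,8-dimethyl-2H-chromen-2-yl]propyl}-1,2-dimethylcyclopentyl]-4-methylpent-2-yne-1,4-diol (both C1 epimers) | COc1cc(C)c2c(c1)C=C[C@@](C)(CC(OC)(OC)C[C@]3(C)CCC[C@]3(C)C(O)C#CC(C)(C)O)O2 | intermediate
34 | 1-[(1S,2S)-2-{2,2-dimethoxy-3-[(2R)-6-methoxy-2,8-dimethyl-2H-chromen-2-yl]propyl}-1,2-dimethylcyclopentyl]-4-hydroxy-4-methylpent-2-yn-1-one | COc1cc(C)c2c(c1)C=C[C@@](C)(CC(OC)(OC)C[C@]3(C)CCC[C@]3(C)C(=O)C#CC(C)(C)O)O2 | intermediate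
35 | 4-hydroxy-1-[(1S,2S)-2-{3-[(2R)-6-methoxy-2,8-dimethyl-2H-chromen-2-yl]-2-oxopropyl}-1,2-dimethylcyclopentyl]-4-methylpent-2-yn-1-one | COc1cc(C)c2c(c1)C=C[C@@](C)(CC(=O)C[C@]3(C)CCC[C@]3(C)C(=O)C#CC(C)(C)O)O2 | intermediate
36 | (2Z)-4-hydroxy-1-[(1S,2S)-2-{3-[(2R)-6-methoxy-2,8-dimethyl-2H-chromen-2-yl]-2-oxopropyl}-1,2-dimethylcyclopentyl]-4-methylpent-2-en-1-one | COc1cc(C)c2c(c1)C=C[C@@](C)(CC(=O)C[C@]1(C)CCC[C@]1(C)C(=O)/C=C\C(C)(C)O)O2 | target

**Step count.** Total: 23 steps. Longest linear sequence: 19 steps (1–8, 11, 12, 15–23); steps 9–10 (epoxide) and 13–14 (arene) are side branches.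

**Steps most likely to fail**

Step 3. Discrimination between the two dioxinone faces, or between the two orientations of the alkene, may be incomplete; either error gives the enantiomeric cyclopentane after step 4. Hydrogen transfer inside the 1,4-biradical may also compete with ring closure. The fallback sets out from 2 and comes back at 8: control by the auxiliary is given up and the enantiomers are separated afterwards. Compound 2 is thermolysed in toluene containing acetone to give 2,2-dimethyl-4H-1,3-dioxin-4-one F1. Irradiation of F1 with 6 under the conditions of step 3 should give the racemic cis-fused photoadduct F2, of which only cis ring fusion is then required. Methanolysis as in step 4 gives the racemic formyl ester F3, and preparative chromatography on a chiral stationary phase delivers its (1S,2S) enantiomer, which is 8.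

Step 17. The palladium cycle may stall on the doubly ortho-substituted, electron-rich aryl bromide, with protodebromination or β-carbon elimination of the tertiary alkoxide in place of C–O reductive elimination. The fallback sets out from 22 and comes back at 29, and steps 13–16 are then not needed: the aryl–oxygen bond is made first and the ring is closed at carbon. The potassium alkoxide of 22 (KHMDS, THF–DMF) displaces fluoride from 4-fluoro-3-methylbenzaldehyde by SNAr, which leaves the bonds at C2 untouched and gives the aryl ether aldehyde F4. Dakin oxidation (mCPBA, NaHCO3) gives the aryl formate F5, methanolysis (K2CO3, MeOH) the phenol F6, and methylation (MeI, K2CO3, acetone) the 4-methoxy-2-methylphenyl propargyl ether F7. Gold(I)-catalysed 6-endo hydroarylation of F7 ([JohnPhosAu(MeCN)]SbF6, CH2Cl2, rt) at its only free ortho position should then give 29.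

Step 23. The ynone may be over-reduced, the Z enone may isomerise to E on the catalyst, or hydrogen may add to the conjugated system in a non-selective way. The fallback sets out from 33 and comes back at 36: the triple bond is reduced before the ketone exists. Lindlar hydrogenation of 33 gives the (Z)-allylic diol F8, buffered DMP oxidises only its secondary allylic alcohol to the (Z)-enone ketal F9, and PPTS in wet acetone as in step 22 gives 36.

**Further compounds**

F1 | step 3 | 2,2-dimethyl-4H-1,3-dioxin-4-one | CC1(C)OC=CC(=O)O1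
F2 | step 3 | racemic cis-fused photoadduct of F1 and 6 (cis-anti-cis; one enantiomer drawn) | CC1(C)O[C@H]2[C@@H](C(=O)O1)[C@]3(C)CCC[C@]23C
F3 | step 3 | racemic methyl 2-(cis-2-formyl-1,2-dimethylcyclopentyl)acetate (one enantiomer drawn) | COC(=O)C[C@]1(C)CCC[C@]1(C)C=O
F4 | step 17 | 4-{[(3R)-6-{(1S,2S)-2-[(tert-butyldiphenylsilyloxy)methyl]-1,2-dimethylcyclopentyl}-5,5-dimethoxy-3-methylhex-1-yn-3-yl]oxy}-3-methylbenzaldehyde | Cc1cc(C=O)ccc1O[C@@](C)(C#C)CC(OC)(OC)C[C@]2(C)CCC[C@]2(C)CO[Si](c3ccccc3)(c3ccccc3)C(C)(C)C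
F5 | step 17 | aryl formate from Dakin oxidation of F4 | Cc1cc(OC=O)ccc1O[C@@](C)(C#C)CC(OC)(OC)C[C@]2(C)CCC[C@]2(C)CO[Si](c3ccccc3)(c3ccccc3)C(C)(C)C
F6 | step 17 | 4-{[(3R)-6-{(1S,2S)-2-[(tert-butyldiphenylsilyloxy)methyl]-1,2-dimethylcyclopentyl}-5,5-dimethoxy-3-methylhex-1-yn-3-yl]oxy}-3-methylphenol | Cc1cc(O)ccc1O[C@@](C)(C#C)CC(OC)(OC)C[C@]2(C)CCC[C@]2(C)CO[Si](c3ccccc3)(c3ccccc3)C(C)(C)C
F7 | step 17 | 4-methoxy-2-methylphenyl ether of 22 | COc1ccc(O[C@@](C)(C#C)CC(OC)(OC)C[C@]2(C)CCC[C@]2(C)CO[Si](c3ccccc3)(c3ccccc3)C(C)(C)C)c(C)c1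
F8 | step 23 | (2Z)-1-[(1S,2S)-2-{2,2-dimethoxy-3-[(2R)-6-methoxy-2,8-dimethyl-2H-chromen-2-yl]propyl}-1,2-dimethylcyclopentyl]-4-methylpent-2-ene-1,4-diol (both C1 epimers) | COc1cc(C)c2c(c1)C=C[C@@](C)(CC(OC)(OC)C[C@]3(C)CCC[C@]3(C)C(O)/C=C\C(C)(C)O)O2
F9 | step 23 | (2Z)-1-[(1S,2S)-2-{2,2-dimethoxy-3-[(2R)-6-methoxy-2,8-dimethyl-2H-chromen-2-yl]propyl}-1,2-dimethylcyclopentyl]-4-hydroxy-4-methylpent-2-en-1-one | COc1cc(C)c2c(c1)C=C[C@@](C)(CC(OC)(OC)C[C@]3(C)CCC[C@]3(C)C(=O)/C=C\C(C)(C)O)O2
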